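**Retrosynthetic overview**
1. The last C–C bond cut is between C5 of the dihydrobenzofuran and benzylic C2 of the 3,7-dioxabicyclo[3.3.0]octane. An aryllithium adds to an endo-guaiacyl furofuranone, and hydride delivery to the convex face of the derived oxocarbenium ion puts the second aryl group endo as well (all four carbons of the bicycle S).
2. The plan rests on C2 of the dihydrofuran ring (ring atoms O1, C2, C3, C3a, C7a): it is benzylic, carries the phenolic oxygen O1 and is cis to C3. A cis C2/C3 pair equals a syn-aldol pair after one inversion at C2, so O1–C2 is cut to a syn 2-(2-hydroxyaryl)-1-arylpropan-1-ol that is closed by Mitsunobu etherification.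
3. The syn pair comes from an Evans boron aldol between an arylacetyl imide (from 5-bromo-o-vanillin) and O-tosylvanillin; the tosylate makes the C2 aryl group a poor cation donor.
4. The furofuranone comes from the C2-symmetric (1S,5S)-dilactone. This is built on succinic anhydride: a succinyl bis-imide takes two benzyloxymethyl groups by successive titanium-enolate alkylations, then hydrogenolysis and lactonisation follow, and the dilactone is arylated and reduced once.
5. Ring order: both lactone rings of the dilactone in one operation; the dihydrofuran ring of the benzofuran (key step); then the two lactone rings are turned, one after the other, into the aryl-bearing tetrahydrofuran rings.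

Key step: step 11

Remark: lactols 35 and 38 are written ring-closed with no descriptor at the hemiketal carbon, because each may be an anomer mixture in equilibrium with its hydroxy ketone and that carbon is set only in the next reduction; enol ether 3 is an E/Z mixture.

**Route**

Step 1
Reactants: 1 5-bromo-2-hydroxy-3-methoxybenzaldehyde
Product: 2 2-(allyloxy)-5-bromo-3-methoxybenzaldehyde
Conditions: allyl bromide, K2CO3, DMF, rt
Reagents that add atoms: allyl bromide, C=CCBr
Why: Williamson etherification of the acidic ortho-formyl phenol should give the allyl ether, a phenol mask that tolerates ylide, boron enolate and hydride chemistry and is removable later with zerovalent palladium.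

Step 2
Reactants: 2 2-(allyloxy)-5-bromo-3-methoxybenzaldehyde
Product: 3 1-(allyloxy)-4-bromo-2-methoxy-6-(2-methoxyethenyl)benzene
Conditions: MeOCH2PPh3Cl, KOtBu, THF, 0 °C → rt
Reagents that add atoms: (methoxymethyl)triphenylphosphonium chloride, COC[P+](c1ccccc1)(c1ccccc1)c1ccccc1.[Cl-]
Why: Wittig methoxymethylenation should homologate the aldehyde by one carbon to the enol ether, whose E/Z geometry is irrelevant because it is hydrolysed next.

Step 3
Reactants: 3 1-(allyloxy)-4-bromo-2-methoxy-6-(2-methoxyethenyl)benzene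
Product: 4 2-[2-(allyloxy)-5-bromo-3-methoxyphenyl]acetaldehyde
Conditions: 2 M aq. HCl, THF, 50 °C
Reagents that add atoms: water, O
Why: acid-catalysed enol ether hydrolysis (C-protonation, hemiacetal, loss of methanol) should give the arylacetaldehyde, to be used crude, while the aryl allyl ether and the aryl bromide are inert.

Step 4
Reactants: 4 2-[2-(allyloxy)-5-bromo-3-methoxyphenyl]acetaldehyde
Product: 5 2-[2-(allyloxy)-5-bromo-3-methoxyphenyl]acetic acid
Conditions: NaClO2, NaH2PO4, 2-methyl-2-butene, t-BuOH/H2O, rt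
Reagents that add atoms: sodium chlorite, [Na+].[O-]Cl=O
Why: Pinnick oxidation should convert the aldehyde into the acid, with excess 2-methyl-2-butene trapping hypochlorous acid before it can reach the allyl group or the electron-rich ring.

Step 5
Reactants: 5 2-[2-(allyloxy)-5-bromo-3-methoxyphenyl]acetic acid, 6 (R)-4-benzyloxazolidin-2-one
Product: 8 (R)-3-{2-[2-(allyloxy)-5-bromo-3-methoxyphenyl]acetyl}-4-benzyloxazolidin-2-one, via mixed pivalic anhydride 7 (not isolated)
Conditions: PivCl, Et3N, THF, −20 °C; then LiCl, 6, −20 °C → rt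
Reagents that add atoms: none
Why: N-acylation of the oxazolidinone through the mixed anhydride should occur at the less hindered arylacetyl carbonyl and install the (R)-auxiliary required for the aldol sense of step 7.

Step 6
Reactants: 9 vanillin
Product: 10 4-formyl-2-methoxyphenyl 4-methylbenzenesulfonate
Conditions: TsCl, Et3N, DMAP (cat.), CH2Cl2, 0 °C → rt
Reagents that add atoms: 4-toluenesulfonyl chloride, Cc1ccc(cc1)S(Cl)(=O)=O
Why: O-sulfonylation of the phenol should give the aryl tosylate, which protects the phenol and lowers the donor power of the para oxygen for step 11.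

Step 7
Reactants: 8 (R)-3-{2-[2-(allyloxy)-5-bromo-3-methoxyphenyl]acetyl}-4-benzyloxazolidin-2-one, 10 4-formyl-2-methoxyphenyl 4-methylbenzenesulfonate
Product: 13 (R)-3-[(2R,3R)-2-(2-allyloxy-5-bromo-3-methoxyphenyl)-3-hydroxy-3-(3-methoxy-4-tosyloxyphenyl)propanoyl]-4-benzyloxazolidin-2-one, via dibutylboron Z-enolate 11 (not isolated), via dibutylboron aldolate 12 (not isolated)
Conditions: Bu2BOTf, iPr2NEt, CH2Cl2, −78 → 0 °C; 10, −78 → 0 °C; pH 7 phosphate buffer, MeOH, 30% H2O2, 0 °C
Reagents that add atoms: none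
Why: Evans syn-aldol, in which the Z boron enolate should add to the aldehyde through a chair-like six-membered transition state on the enolate face away from the benzyl group of the (R)-auxiliary, setting both new centres as the (2R,3R) syn pair.

Step 8
Reactants: 13 (R)-3-[(2R,3R)-2-(2-allyloxy-5-bromo-3-methoxyphenyl)-3-hydroxy-3-(3-methoxy-4-tosyloxyphenyl)propanoyl]-4-benzyloxazolidin-2-one
Product: 14 (1R,2S)-2-(2-allyloxy-5-bromo-3-methoxyphenyl)-1-(3-methoxy-4-tosyloxyphenyl)propane-1,3-diol
Conditions: LiBH4, MeOH (1 equiv), THF, 0 °C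
Reagents that add atoms: none
Why: reductive cleavage of the imide by LiBH4 should give the primary alcohol and release the auxiliary without touching the aryl tosylate, aryl bromide, allyl ether or either stereocentre (the descriptor at C2 changes only through CIP priorities).

Step 9
Reactants: 14 (1R,2S)-2-(2-allyloxy-5-bromo-3-methoxyphenyl)-1-(3-methoxy-4-tosyloxyphenyl)propane-1,3-diol
Product: 15 (1R,2S)-2-(2-allyloxy-5-bromo-3-methoxyphenyl)-1-(3-methoxy-4-tosyloxyphenyl)-3-(triisopropylsilyloxy)propan-1-ol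
Conditions: TIPSCl, imidazole, DMF, 0 °C → rt
Reagents that add atoms: triisopropylsilyl chloride, CC(C)[Si](Cl)(C(C)C)C(C)C
Why: silylation with the bulky chloride should select the primary hydroxyl over the hindered secondary benzylic one, leaving the latter as the only free aliphatic hydroxyl.

Step 10
Reactants: 15 (1R,2S)-2-(2-allyloxy-5-bromo-3-methoxyphenyl)-1-(3-methoxy-4-tosyloxyphenyl)-3-(triisopropylsilyloxy)propan-1-ol
Product: 16 (1R,2S)-2-(5-bromo-2-hydroxy-3-methoxyphenyl)-1-(3-methoxy-4-tosyloxyphenyl)-3-(triisopropylsilyloxy)propan-1-ol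
Conditions: Pd(PPh3)4 (5 mol %), morpholine, THF, rt
Reagents that add atoms: none
Why: Tsuji–Trost deallylation, in which zerovalent palladium ionises the aryl allyl ether and morpholine traps the allyl unit, should free the phenol at room temperature, where the aryl bromide and aryl tosylate do not undergo oxidative addition.

Step 11
Reactants: 16 (1R,2S)-2-(5-bromo-2-hydroxy-3-methoxyphenyl)-1-(3-methoxy-4-tosyloxyphenyl)-3-(triisopropylsilyloxy)propan-1-ol
Product: 18 (2S,3S)-5-bromo-7-methoxy-2-(3-methoxy-4-tosyloxyphenyl)-3-[(triisopropylsilyloxy)methyl]-2,3-dihydrobenzofuran, via alkoxyphosphonium phenoxide 17 (not isolated)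
Conditions: PPh3, DIAD, THF (0.02 M), 0 °C → rt
Reagents that add atoms: none
Why: PPh3 and DIAD form the betaine, which deprotonates the phenol and passes the phosphonium group to the only free aliphatic hydroxyl, the benzylic one, to give alkoxyphosphonium phenoxide 17. The tethered phenoxide then expels triphenylphosphine oxide from the rear in an intramolecular Mitsunobu etherification, the known way to close 2-aryl-2,3-dihydrobenzofurans from 2-(2-hydroxyaryl)-1-arylethanols. The dihydrofuran ring closes in the 5-exo-tet mode with formation of O1–C2. The C2 centre arises by inversion of the (1R) carbinol carbon fixed in step 7, so the syn precursor should give the cis (2S,3S) ring, and C3 is not touched. The step needs SN2 displacement to win over ionisation to a benzylic cation (which would leak to the more stable trans isomer) and over E2 loss to a stilbene; the sulfonate on the para oxygen of the C2 aryl group makes that ring a poor cation donor, and the five-membered tether with high dilution favours the intramolecular displacement.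

Step 12
Reactants: 18 (2S,3S)-5-bromo-7-methoxy-2-(3-methoxy-4-tosyloxyphenyl)-3-[(triisopropylsilyloxy)methyl]-2,3-dihydrobenzofuran
Product: 19 (2S,3S)-5-bromo-2-(4-hydroxy-3-methoxyphenyl)-7-methoxy-3-[(triisopropylsilyloxy)methyl]-2,3-dihydrobenzofuran
Conditions: Mg turnings, MeOH, rt
Reagents that add atoms: none
Why: reductive desulfonylation with Mg in methanol (electron transfer into the tosyl arene and S–O cleavage) should free the phenol at room temperature, while the electron-rich aryl bromide, the silyl ether and the cis ring should be inert.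

Step 13
Reactants: 19 (2S,3S)-5-bromo-2-(4-hydroxy-3-methoxyphenyl)-7-methoxy-3-[(triisopropylsilyloxy)methyl]-2,3-dihydrobenzofuran
Product: 20 (2S,3S)-5-bromo-2-[4-(tert-butyldimethylsilyloxy)-3-methoxyphenyl]-7-methoxy-3-[(triisopropylsilyloxy)methyl]-2,3-dihydrobenzofuran
Conditions: TBSCl, imidazole, DMF, rt
Reagents that add atoms: tert-butyldimethylsilyl chloride, CC(C)(C)[Si](C)(C)Cl
Why: silylation of the phenol should give an aryl silyl ether that tolerates the aryllithium of step 22, unlike the sulfonate it replaces.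

Step 14
Reactants: 21 4-bromo-2-methoxyphenol
Product: 22 (4-bromo-2-methoxyphenoxy)(tert-butyl)dimethylsilane
Conditions: TBSCl, imidazole, DMF, rt
Reagents that add atoms: tert-butyldimethylsilyl chloride, CC(C)(C)[Si](C)(C)Cl
Why: phenol silylation should mask the acidic hydroxyl ahead of bromine–lithium exchange.

Step 15
Reactants: 6 (R)-4-benzyloxazolidin-2-one, 23 succinic anhydride
Product: 25 4-[(R)-4-benzyl-2-oxooxazolidin-3-yl]-4-oxobutanoic acid, via lithium oxazolidinide 24 (not isolated)
Conditions: n-BuLi, THF, −78 °C; 23, −78 → 0 °C; aq. HCl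
Reagents that add atoms: none
Why: ring-opening N-acylation, in which the lithiated oxazolidinone opens the cyclic anhydride once and the lithium carboxylate so formed cannot acylate a second time, should give the mono-imide acid.

Step 16
Reactants: 25 4-[(R)-4-benzyl-2-oxooxazolidin-3-yl]-4-oxobutanoic acid, 6 (R)-4-benzyloxazolidin-2-one
Product: 27 1,4-bis[(R)-4-benzyl-2-oxooxazolidin-3-yl]butane-1,4-dione, via mixed pivalic anhydride 26 (not isolated)
Conditions: PivCl, Et3N, THF, −20 °C; then LiCl, 6, −20 °C → rt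
Reagents that add atoms: none
Why: N-acylation of a second molecule of the oxazolidinone through the mixed anhydride, at the less hindered succinyl carbonyl, should give the C2-symmetric succinyl bis-imide, in which each future stereocentre sits next to its own (R)-auxiliary.

Step 17
Reactants: 27 1,4-bis[(R)-4-benzyl-2-oxooxazolidin-3-yl]butane-1,4-dione
Product: 29 (S)-2-[(benzyloxy)methyl]-1,4-bis[(R)-4-benzyl-2-oxooxazolidin-3-yl]butane-1,4-dione, via trichlorotitanium Z-enolate 28 (not isolated)
Conditions: TiCl4 (1.05 equiv), iPr2NEt (1.1 equiv), CH2Cl2, 0 °C; BnOCH2Cl, 0 °C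
Reagents that add atoms: benzyl chloromethyl ether, ClCOCc1ccccc1
Why: Evans titanium-enolate alkylation, in which soft enolisation of one of the two equivalent imides gives the chelated Z enolate and the benzyloxymethyl electrophile enters on the face away from the benzyl group of the (R)-auxiliary, should set C2 as S, with one equivalent of base holding the reaction at monoalkylation.

Step 18
Reactants: 29 (S)-2-[(benzyloxy)methyl]-1,4-bis[(R)-4-benzyl-2-oxooxazolidin-3-yl]butane-1,4-dione
Product: 31 (2S,3S)-2,3-bis[(benzyloxy)methyl]-1,4-bis[(R)-4-benzyl-2-oxooxazolidin-3-yl]butane-1,4-dione, via trichlorotitanium Z-enolate 30 (not isolated)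
Conditions: TiCl4 (1.05 equiv), iPr2NEt (1.1 equiv), CH2Cl2, 0 °C; BnOCH2Cl, 0 °C
Reagents that add atoms: benzyl chloromethyl ether, ClCOCc1ccccc1
Why: a second Evans titanium-enolate alkylation, in which soft enolisation takes the remaining methylene (the substituted α-carbon is shielded by allylic strain, so no enolate with a β-benzyloxy group forms) and the (R)-auxiliary on that side again directs the electrophile to the face away from its benzyl group, should set C3 as S and give the C2-symmetric isomer.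

Step 19
Reactants: 31 (2S,3S)-2,3-bis[(benzyloxy)methyl]-1,4-bis[(R)-4-benzyl-2-oxooxazolidin-3-yl]butane-1,4-dione
Product: 33 (1S,5S)-3,7-dioxabicyclo[3.3.0]octane-2,6-dione, via diol bis-imide 32 (not isolated)
Conditions: H2 (1 atm), Pd/C, EtOAc, rt; then camphorsulfonic acid (cat.), CH2Cl2, rt
Reagents that add atoms: none
Why: hydrogenolysis of both benzyl ethers followed by attack of each primary hydroxyl on the distal imide carbonyl (two 5-exo-trig lactonisations with loss of both auxiliaries) should give the cis-fused dilactone, whose ring fusion follows from the (S,S) centres, which are not touched.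

Step 20
Reactants: 22 (4-bromo-2-methoxyphenoxy)(tert-butyl)dimethylsilane, 33 (1S,5S)-3,7-dioxabicyclo[3.3.0]octane-2,6-dione
Product: 35 (1S,5S)-6-[4-(tert-butyldimethylsilyloxy)-3-methoxyphenyl]-6-hydroxy-3,7-dioxabicyclo[3.3.0]octan-2-one, via aryllithium 34 (not isolated)
Conditions: n-BuLi, THF, −78 °C; cannulated into 33 (2 equiv), THF, −78 °C; AcOH, −78 °C
Reagents that add atoms: none
Why: bromine–lithium exchange and addition of the aryllithium to one of the two equivalent lactone carbonyls should stop at the lactol because the tetrahedral lithium alkoxide persists at −78 °C, and the excess of dilactone limits attack on the second lactone.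

Step 21
Reactants: 35 (1S,5S)-6-[4-(tert-butyldimethylsilyloxy)-3-methoxyphenyl]-6-hydroxy-3,7-dioxabicyclo[3.3.0]octan-2-one
Product: 36 (1S,5S,6S)-6-[4-(tert-butyldimethylsilyloxy)-3-methoxyphenyl]-3,7-dioxabicyclo[3.3.0]octan-2-one
Conditions: Et3SiH, BF3·OEt2, CH2Cl2, −78 °C
Reagents that add atoms: none
Why: ionic hydrogenation, in which BF3 ionises the lactol to the aryl-stabilised bicyclic oxocarbenium ion and Et3SiH delivers hydride to its convex face, should place the aryl group on the concave (endo) face and set C6 as S.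

Step 22
Reactants: 20 (2S,3S)-5-bromo-2-[4-(tert-butyldimethylsilyloxy)-3-methoxyphenyl]-7-methoxy-3-[(triisopropylsilyloxy)methyl]-2,3-dihydrobenzofuran, 36 (1S,5S,6S)-6-[4-(tert-butyldimethylsilyloxy)-3-methoxyphenyl]-3,7-dioxabicyclo[3.3.0]octan-2-one
Product: 38 (1S,5S,6S)-2-{(2S,3S)-2-[4-(tert-butyldimethylsilyloxy)-3-methoxyphenyl]-7-methoxy-3-[(triisopropylsilyloxy)methyl]-2,3-dihydrobenzofuran-5-yl}-6-[4-(tert-butyldimethylsilyloxy)-3-methoxyphenyl]-3,7-dioxabicyclo[3.3.0]octan-2-ol, via aryllithium 37 (not isolated)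
Conditions: n-BuLi, THF, −78 °C; then 36 (1.2 equiv), −78 °C; AcOH, −78 °C
Reagents that add atoms: none
Why: bromine–lithium exchange at C5 of the benzofuran is faster than any deprotonation at −78 °C, and addition of the aryllithium to the lactone carbonyl should give the lactol, forming the last carbon–carbon bond without touching an existing stereocentre.

Step 23
Reactants: 38 (1S,5S,6S)-2-{(2S,3S)-2-[4-(tert-butyldimethylsilyloxy)-3-methoxyphenyl]-7-methoxy-3-[(triisopropylsilyloxy)methyl]-2,3-dihydrobenzofuran-5-yl}-6-[4-(tert-butyldimethylsilyloxy)-3-methoxyphenyl]-3,7-dioxabicyclo[3.3.0]octan-2-ol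
Product: 39 (1S,2S,5S,6S)-2-{(2S,3S)-2-[4-(tert-butyldimethylsilyloxy)-3-methoxyphenyl]-7-methoxy-3-[(triisopropylsilyloxy)methyl]-2,3-dihydrobenzofuran-5-yl}-6-[4-(tert-butyldimethylsilyloxy)-3-methoxyphenyl]-3,7-dioxabicyclo[3.3.0]octane
Conditions: Et3SiH, BF3·OEt2, CH2Cl2, −78 °C
Reagents that add atoms: none
Why: ionic hydrogenation of the lactol, with hydride again delivered to the convex face of the oxocarbenium ion, should set C2 of the bicycle as S with the new aryl group endo, the low temperature keeping the other benzylic C–O bonds from ionising.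

Step 24
Reactants: 39 (1S,2S,5S,6S)-2-{(2S,3S)-2-[4-(tert-butyldimethylsilyloxy)-3-methoxyphenyl]-7-methoxy-3-[(triisopropylsilyloxy)methyl]-2,3-dihydrobenzofuran-5-yl}-6-[4-(tert-butyldimethylsilyloxy)-3-methoxyphenyl]-3,7-dioxabicyclo[3.3.0]octane
Product: 40 (1S,2S,5S,6S)-2-[(2S,3S)-2-(4-hydroxy-3-methoxyphenyl)-3-(hydroxymethyl)-7-methoxy-2,3-dihydrobenzofuran-5-yl]-6-(4-hydroxy-3-methoxyphenyl)-3,7-dioxabicyclo[3.3.0]octane
Conditions: Bu4NF, AcOH, THF, 0 °C → rt
Reagents that add atoms: none
Why: fluoride should cleave the two aryl silyl ethers and the primary silyl ether, and the acetic acid buffer keeps the phenols protonated so that the para-hydroxybenzylic ethers are not opened through quinone methides and no stereocentre is touched.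

**Compound list**
1 | 5-bromo-2-hydroxy-3-methoxybenzaldehyde | COc1cc(Br)cc(C=O)c1O | starting material
2 | 2-(allyloxy)-5-bromo-3-methoxybenzaldehyde | COc1cc(Br)cc(C=O)c1OCC=C | intermediate
3 | 1-(allyloxy)-4-bromo-2-methoxy-6-(2-methoxyethenyl)benzene (E/Z mixture) | COC=Cc1cc(Br)cc(OC)c1OCC=C | intermediate
4 | 2-[2-(allyloxy)-5-bromo-3-methoxyphenyl]acetaldehyde | O=CCc1cc(Br)cc(OC)c1OCC=C | intermediate
5 | 2-[2-(allyloxy)-5-bromo-3-methoxyphenyl]acetic acid | OC(=O)Cc1cc(Br)cc(OC)c1OCC=C | intermediate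
6 | (R)-4-benzyloxazolidin-2-one | O=C1OC[C@@H](Cc2ccccc2)N1 | starting material
7 | mixed anhydride of 5 with pivalic acid | CC(C)(C)C(=O)OC(=O)Cc1cc(Br)cc(OC)c1OCC=C | intermediate
8 | (R)-3-{2-[2-(allyloxy)-5-bromo-3-methoxyphenyl]acetyl}-4-benzyloxazolidin-2-one | O=C(Cc1cc(Br)cc(OC)c1OCC=C)N1C(=O)OC[C@H]1Cc1ccccc1 | intermediate
9 | vanillin | COc1cc(C=O)ccc1O | starting material
10 | 4-formyl-2-methoxyphenyl 4-methylbenzenesulfonate | COc1cc(C=O)ccc1OS(=O)(=O)c1ccc(C)cc1 | intermediate
11 | Z dibutylboron enolate of 8 | CCCCB(CCCC)O/C(=C\c1cc(Br)cc(OC)c1OCC=C)N1C(=O)OC[C@H]1Cc1ccccc1 | intermediate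
12 | dibutylboron aldolate of 13 | Brc1cc(OC)c(OCC=C)c(c1)[C@@H](C(=O)N1C(=O)OC[C@H]1Cc1ccccc1)[C@H](c1ccc(OS(=O)(=O)c2ccc(C)cc2)c(OC)c1)OB(CCCC)CCCC | intermediate
13 | (R)-3-[(2R,3R)-2-(2-allyloxy-5-bromo-3-methoxyphenyl)-3-hydroxy-3-(3-methoxy-4-tosyloxyphenyl)propanoyl]-4-benzyloxazolidin-2-one | Brc1cc(OC)c(OCC=C)c(c1)[C@@H](C(=O)N1C(=O)OC[C@H]1Cc1ccccc1)[C@H](c1ccc(OS(=O)(=O)c2ccc(C)cc2)c(OC)c1)O | intermediate
14 | (1R,2S)-2-(2-allyloxy-5-bromo-3-methoxyphenyl)-1-(3-methoxy-4-tosyloxyphenyl)propane-1,3-diol | Brc1cc(OC)c(OCC=C)c(c1)[C@@H](CO)[C@H](c1ccc(OS(=O)(=O)c2ccc(C)cc2)c(OC)c1)O | intermediate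
15 | (1R,2S)-2-(2-allyloxy-5-bromo-3-methoxyphenyl)-1-(3-methoxy-4-tosyloxyphenyl)-3-(triisopropylsilyloxy)propan-1-ol | Brc1cc(OC)c(OCC=C)c(c1)[C@@H](CO[Si](C(C)C)(C(C)C)C(C)C)[C@H](c1ccc(OS(=O)(=O)c2ccc(C)cc2)c(OC)c1)O | intermediate
16 | (1R,2S)-2-(5-bromo-2-hydroxy-3-methoxyphenyl)-1-(3-methoxy-4-tosyloxyphenyl)-3-(triisopropylsilyloxy)propan-1-ol (syn) | Brc1cc(OC)c(O)c(c1)[C@@H](CO[Si](C(C)C)(C(C)C)C(C)C)[C@H](c1ccc(OS(=O)(=O)c2ccc(C)cc2)c(OC)c1)O | intermediate
17 | alkoxyphosphonium phenoxide from 16 | Brc1cc(OC)c([O-])c(c1)[C@@H](CO[Si](C(C)C)(C(C)C)C(C)C)[C@H](c1ccc(OS(=O)(=O)c2ccc(C)cc2)c(OC)c1)O[P+](c1ccccc1)(c1ccccc1)c1ccccc1 | intermediate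
18 | (2S,3S)-5-bromo-7-methoxy-2-(3-methoxy-4-tosyloxyphenyl)-3-[(triisopropylsilyloxy)methyl]-2,3-dihydrobenzofuran (cis) | Brc1cc(OC)c2c(c1)[C@@H](CO[Si](C(C)C)(C(C)C)C(C)C)[C@@H](c1ccc(OS(=O)(=O)c3ccc(C)cc3)c(OC)c1)O2 | intermediate
19 | (2S,3S)-5-bromo-2-(4-hydroxy-3-methoxyphenyl)-7-methoxy-3-[(triisopropylsilyloxy)methyl]-2,3-dihydrobenzofuran | Brc1cc(OC)c2c(c1)[C@@H](CO[Si](C(C)C)(C(C)C)C(C)C)[C@@H](c1ccc(O)c(OC)c1)O2 | intermediate
20 | (2S,3S)-5-bromo-2-[4-(tert-butyldimethylsilyloxy)-3-methoxyphenyl]-7-methoxy-3-[(triisopropylsilyloxy)methyl]-2,3-dihydrobenzofuran | Brc1cc(OC)c2c(c1)[C@@H](CO[Si](C(C)C)(C(C)C)C(C)C)[C@@H](c1ccc(O[Si](C)(C)C(C)(C)C)c(OC)c1)O2 | intermediate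
21 | 4-bromo-2-methoxyphenol | COc1cc(Br)ccc1O | starting material
22 | (4-bromo-2-methoxyphenoxy)(tert-butyl)dimethylsilane | COc1cc(Br)ccc1O[Si](C)(C)C(C)(C)C | intermediate
23 | succinic anhydride | O=C1CCC(=O)O1 | starting material
24 | lithium salt of 6 (N-lithio oxazolidinone) | [Li]N1C(=O)OC[C@H]1Cc1ccccc1 | intermediate
25 | 4-[(R)-4-benzyl-2-oxooxazolidin-3-yl]-4-oxobutanoic acid | OC(=O)CCC(=O)N1C(=O)OC[C@H]1Cc1ccccc1 | intermediate
26 | mixed anhydride of 25 with pivalic acid | CC(C)(C)C(=O)OC(=O)CCC(=O)N1C(=O)OC[C@H]1Cc1ccccc1 | intermediate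
27 | 1,4-bis[(R)-4-benzyl-2-oxooxazolidin-3-yl]butane-1,4-dione | O=C(CCC(=O)N1C(=O)OC[C@H]1Cc1ccccc1)N1C(=O)OC[C@H]1Cc1ccccc1 | intermediate
28 | Z trichlorotitanium enolate of 27 | Cl[Ti](Cl)(Cl)O/C(=C\CC(=O)N1C(=O)OC[C@H]1Cc1ccccc1)N1C(=O)OC[C@H]1Cc1ccccc1 | intermediate
29 | (S)-2-[(benzyloxy)methyl]-1,4-bis[(R)-4-benzyl-2-oxooxazolidin-3-yl]butane-1,4-dione | O=C([C@H](COCc1ccccc1)CC(=O)N1C(=O)OC[C@H]1Cc1ccccc1)N1C(=O)OC[C@H]1Cc1ccccc1 | intermediate
30 | Z trichlorotitanium enolate of 29 (at the unsubstituted α-carbon) | Cl[Ti](Cl)(Cl)O/C(=C\[C@@H](COCc1ccccc1)C(=O)N1C(=O)OC[C@H]1Cc1ccccc1)N1C(=O)OC[C@H]1Cc1ccccc1 | intermediate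
31 | (2S,3S)-2,3-bis[(benzyloxy)methyl]-1,4-bis[(R)-4-benzyl-2-oxooxazolidin-3-yl]butane-1,4-dione | O=C([C@H](COCc1ccccc1)[C@@H](COCc1ccccc1)C(=O)N1C(=O)OC[C@H]1Cc1ccccc1)N1C(=O)OC[C@H]1Cc1ccccc1 | intermediate
32 | (2S,3S)-2,3-bis(hydroxymethyl)-1,4-bis[(R)-4-benzyl-2-oxooxazolidin-3-yl]butane-1,4-dione | O=C([C@H](CO)[C@@H](CO)C(=O)N1C(=O)OC[C@H]1Cc1ccccc1)N1C(=O)OC[C@H]1Cc1ccccc1 | intermediate
33 | (1S,5S)-3,7-dioxabicyclo[3.3.0]octane-2,6-dione (cis-fused, C2-symmetric) | O=C1OC[C@@H]2[C@H]1COC2=O | intermediate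
34 | 4-(tert-butyldimethylsilyloxy)-3-methoxyphenyllithium | [Li]c1ccc(O[Si](C)(C)C(C)(C)C)c(OC)c1 | intermediate
35 | (1S,5S)-6-[4-(tert-butyldimethylsilyloxy)-3-methoxyphenyl]-6-hydroxy-3,7-dioxabicyclo[3.3.0]octan-2-one (C6 not defined) | COc1cc(C2(O)OC[C@@H]3[C@H]2COC3=O)ccc1O[Si](C)(C)C(C)(C)C | intermediate
36 | (1S,5S,6S)-6-[4-(tert-butyldimethylsilyloxy)-3-methoxyphenyl]-3,7-dioxabicyclo[3.3.0]octan-2-one (aryl endo) | COc1cc([C@H]2OC[C@@H]3[C@H]2COC3=O)ccc1O[Si](C)(C)C(C)(C)C | intermediate
37 | aryllithium from 20 (lithium at C5 of the benzofuran) | [Li]c1cc(OC)c2c(c1)[C@@H](CO[Si](C(C)C)(C(C)C)C(C)C)[C@@H](c1ccc(O[Si](C)(C)C(C)(C)C)c(OC)c1)O2 | intermediate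
38 | lactol from 37 and 36: (1S,5S,6S)-2-(benzofuran-5-yl)-6-aryl-3,7-dioxabicyclo[3.3.0]octan-2-ol carrying the three silyl ethers (C2 of the bicycle not defined) | COc1cc([C@H]2OC[C@@H]3[C@H]2COC3(O)c2cc(OC)c3c(c2)[C@@H](CO[Si](C(C)C)(C(C)C)C(C)C)[C@@H](c2ccc(O[Si](C)(C)C(C)(C)C)c(OC)c2)O3)ccc1O[Si](C)(C)C(C)(C)C | intermediate
39 | tris-silyl ether of the target (both aryl groups endo) | COc1cc([C@H]2OC[C@@H]3[C@H]2CO[C@@H]3c2cc(OC)c3c(c2)[C@@H](CO[Si](C(C)C)(C(C)C)C(C)C)[C@@H](c2ccc(O[Si](C)(C)C(C)(C)C)c(OC)c2)O3)ccc1O[Si](C)(C)C(C)(C)C | intermediate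
40 | CNP0303197.1, (1S,2S,5S,6S)-2-[(2S,3S)-2-(4-hydroxy-3-methoxyphenyl)-3-(hydroxymethyl)-7-methoxy-2,3-dihydrobenzofuran-5-yl]-6-(4-hydroxy-3-methoxyphenyl)-3,7-dioxabicyclo[3.3.0]octane | COc1cc([C@H]2OC[C@@H]3[C@H]2CO[C@@H]3c2cc(OC)c3c(c2)[C@@H](CO)[C@@H](c2ccc(O)c(OC)c2)O3)ccc1O | target

**Totals**
Total step count: 24. Longest linear sequence: 15 steps (steps 1–5, 7–13, 22–24).

**Steps most likely to fail**

Step 11. The activated benzylic C–O bond may ionise before the phenoxide attacks, which would erode the inversion and leak to the trans ring, or the alkoxyphosphonium may lose a proton from C3 and eliminate to a stilbene. The fallback sets out from 15 and comes back at 18. The only free hydroxyl of 15 is mesylated (MsCl, Et3N, CH2Cl2, −20 °C) to the secondary benzylic mesylate F1. The allyl group is then removed under neutral conditions (Pd(PPh3)4 cat., PhSiH3, CH2Cl2, rt) to give the phenol mesylate F2. Cs2CO3 in DMF at 0 °C should let the phenoxide displace the mesylate from the rear (Williamson closure, 5-exo-tet, inversion) to give 18.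

Step 18. Enolisation of the methylene next to the new stereocentre may be slow, and the hindered enolate may be alkylated sluggishly. Base may instead take the proton of the substituted α-carbon, with loss of benzyloxide. The auxiliary may also fail to override the neighbouring centre, which would give the (2S,3R) isomer that cannot form the bicyclic dilactone. The fallback sets out from 29 and comes back at 33; it replaces the alkylation by an aldol hydroxymethylation whose product is drained at once by lactonisation, so the two lactone rings are closed one after the other. The titanium enolate of 29 (TiCl4, iPr2NEt, CH2Cl2, 0 °C) is treated with s-trioxane activated by a second equivalent of TiCl4, which should give the hydroxymethyl bis-imide F3, the (R)-auxiliary again fixing the new centre as S. Camphorsulfonic acid in CH2Cl2 should let the free hydroxyl attack the distal imide carbonyl and give the benzyloxymethyl lactone imide F4 with release of one auxiliary; a diastereomer at the new centre would be removed at this crystalline lactone stage. Hydrogenolysis (H2, Pd/C, EtOAc) to the hydroxymethyl lactone imide F5 and a second acid-catalysed lactonisation should give 33.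

Step 23. Hydride delivery to the oxocarbenium ion may lose facial selectivity because the aryl group already on the concave face crowds the position the new aryl group must take. The Lewis acid may also ionise the two labile benzylic C–O bonds (C6–O7 of the bicycle and O1–C2 of the cis dihydrobenzofuran), with epimerisation to the exo or trans isomers. The fallback sets out from 38 and comes back at 39. The hydroxy ketone tautomer of 38 is reduced under reagent control (2-methyl-CBS-oxazaborolidine of the appropriate handedness, BH3·SMe2, THF, −20 °C; CBS reduction) to the (S)-benzylic carbinol, the 1,4-diol F6. The primary hydroxyl is mesylated selectively (MsCl, 2,4,6-collidine, CH2Cl2, −20 °C) to the primary mesylate F7. NaH in THF at 0 °C should let the benzylic alkoxide close the tetrahydrofuran ring at the primary carbon (5-exo-tet), with retention at the benzylic carbon, to give 39 without any Lewis acid.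

**Further compounds**
F1 | step 11 | (1R,2S)-2-[2-(allyloxy)-5-bromo-3-methoxyphenyl]-1-(3-methoxy-4-tosyloxyphenyl)-3-(triisopropylsilyloxy)propyl methanesulfonate | Brc1cc(OC)c(OCC=C)c(c1)[C@@H](CO[Si](C(C)C)(C(C)C)C(C)C)[C@H](c1ccc(OS(=O)(=O)c2ccc(C)cc2)c(OC)c1)OS(C)(=O)=O
F2 | step 11 | (1R,2S)-2-(5-bromo-2-hydroxy-3-methoxyphenyl)-1-(3-methoxy-4-tosyloxyphenyl)-3-(triisopropylsilyloxy)propyl methanesulfonate | Brc1cc(OC)c(O)c(c1)[C@@H](CO[Si](C(C)C)(C(C)C)C(C)C)[C@H](c1ccc(OS(=O)(=O)c2ccc(C)cc2)c(OC)c1)OS(C)(=O)=O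
F3 | step 18 | (2S,3S)-2-[(benzyloxy)methyl]-3-(hydroxymethyl)-1,4-bis[(R)-4-benzyl-2-oxooxazolidin-3-yl]butane-1,4-dione | O=C([C@H](COCc1ccccc1)[C@@H](CO)C(=O)N1C(=O)OC[C@H]1Cc1ccccc1)N1C(=O)OC[C@H]1Cc1ccccc1
F4 | step 18 | (R)-4-benzyl-3-{[(3S,4S)-4-[(benzyloxy)methyl]-5-oxotetrahydrofuran-3-yl]carbonyl}oxazolidin-2-one | O=C1OC[C@@H](C(=O)N2C(=O)OC[C@H]2Cc2ccccc2)[C@H]1COCc1ccccc1
F5 | step 18 | (R)-4-benzyl-3-{[(3S,4S)-4-(hydroxymethyl)-5-oxotetrahydrofuran-3-yl]carbonyl}oxazolidin-2-one | O=C1OC[C@@H](C(=O)N2C(=O)OC[C@H]2Cc2ccccc2)[C@H]1CO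
F6 | step 23 | (S)-carbinol 1,4-diol: (3S,4S,5S)-5-aryl-4-(hydroxymethyl)tetrahydrofuran-3-yl benzofuranyl methanol carrying the three silyl ethers | COc1cc([C@H]2OC[C@H]([C@H]2CO)[C@H](O)c2cc(OC)c3c(c2)[C@@H](CO[Si](C(C)C)(C(C)C)C(C)C)[C@@H](c2ccc(O[Si](C)(C)C(C)(C)C)c(OC)c2)O3)ccc1O[Si](C)(C)C(C)(C)C
F7 | step 23 | primary methanesulfonate of F6 | COc1cc([C@H]2OC[C@H]([C@H]2COS(C)(=O)=O)[C@H](O)c2cc(OC)c3c(c2)[C@@H](CO[Si](C(C)C)(C(C)C)C(C)C)[C@@H](c2ccc(O[Si](C)(C)C(C)(C)C)c(OC)c2)O3)ccc1O[Si](C)(C)C(C)(C)C
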